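The upper 3,4-diarylchroman is cut at C3–C4 and O1–C2. Because C4 sits on C4a of the 7-oxygenated benzo ring, next to the C8a–O1 phenol oxygen, the O1–C8a–C4a–C4 unit can be unmasked as an ortho-quinone methide, while C2–C3 with its aryl group is supplied as an arylacetaldehyde. One aminocatalytic annulation then forges both bonds, closes the pyran ring as a lactol and sets C3 and C4 trans. Its precursor is an acid-labile ortho-hydroxybenzhydrol that already carries the (R)-isoflavan, assembled by Evans alkylation and Mitsunobu ring closure; lactol reduction and hydrogenolysis finish.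

Key step: step 15

Remark: 1 is taken as a catalogue compound; if it has to be made, para-bromination of 2-hydroxy-4-methoxybenzaldehyde (Br2, AcOH) supplies it in one step.

Step 1
Reactants: 1 5-bromo-2-hydroxy-4-methoxybenzaldehyde
Product: 2 2-(benzyloxy)-5-bromo-4-methoxybenzaldehyde
Conditions: BnBr, K2CO3, DMF, 60 °C
Reagents that add atoms: benzyl bromide, BrCc1ccccc1
Why: Williamson ether synthesis on the only acidic OH; the bromine, placed before any ring assembly, later serves as the metalation handle at C5' of the lower ring B, where a late bromination could not tell the two resorcinol-type rings apart.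

Step 2
Reactants: 2 2-(benzyloxy)-5-bromo-4-methoxybenzaldehyde
Product: 4 2-[2-(benzyloxy)-5-bromo-4-methoxyphenyl]acetaldehyde, via methyl enol ether 3 (not isolated)
Conditions: Ph3P(CH2OMe)Cl, KOtBu, THF, 0 °C to rt; then 2 M HCl, 45 °C
Reagents that add atoms: (methoxymethyl)triphenylphosphonium chloride, COC[P+](c1ccccc1)(c1ccccc1)c1ccccc1.[Cl-]; water, O
Why: Wittig methoxymethylenation followed by acid hydrolysis of the enol ether is the standard one-carbon homologation of a benzaldehyde, and benzyl ether and aryl bromide tolerate both stages.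

Step 3
Reactants: 4 2-[2-(benzyloxy)-5-bromo-4-methoxyphenyl]acetaldehyde
Product: 5 2-[2-(benzyloxy)-5-bromo-4-methoxyphenyl]acetic acid
Conditions: NaClO2, NaH2PO4, 2-methyl-2-butene, t-BuOH/H2O, 0 °C to rt
Reagents that add atoms: sodium chlorite, [Na+].[O-]Cl=O
Why: Pinnick oxidation touches only the aldehyde, and the alkene scavenger keeps hypochlorous acid away from the electron-rich ring.

Step 4
Reactants: 5 2-[2-(benzyloxy)-5-bromo-4-methoxyphenyl]acetic acid; 6 (R)-4-benzyloxazolidin-2-one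
Product: 8 (R)-4-benzyl-3-{2-[2-(benzyloxy)-5-bromo-4-methoxyphenyl]acetyl}oxazolidin-2-one, via mixed pivalic anhydride 7 (not isolated)
Conditions: PivCl, Et3N, THF, −20 °C; then 6, LiCl, −20 °C to rt
Reagents that add atoms: none
Why: N-acylation of the oxazolidinone through the mixed pivalic anhydride, which is attacked at the unhindered arylacetyl carbonyl; no organolithium meets the aryl bromide.

Step 5
Reactants: 9 4-(benzyloxy)-2-hydroxybenzaldehyde
Product: 10 4-(benzyloxy)-2-[(tert-butyldimethylsilyl)oxy]benzaldehyde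
Conditions: TBSCl, imidazole, DMF, rt
Reagents that add atoms: tert-butyldimethylsilyl chloride, CC(C)(C)[Si](C)(C)Cl
Why: Silylation of the phenol removes the acidic proton, so that one compound serves both as the source of the lower ring-A benzyl bromide (steps 6–7) and as a proton-free electrophile for the aryllithium in step 12.

Step 6
Reactants: 10 4-(benzyloxy)-2-[(tert-butyldimethylsilyl)oxy]benzaldehyde
Product: 11 {4-(benzyloxy)-2-[(tert-butyldimethylsilyl)oxy]phenyl}methanol
Conditions: NaBH4, MeOH/THF, 0 °C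
Reagents that add atoms: none
Why: Borohydride reduction of the aldehyde in a protic medium, where the new alkoxide is protonated at once and the aryl silyl ether should stay in place.

Step 7
Reactants: 11 {4-(benzyloxy)-2-[(tert-butyldimethylsilyl)oxy]phenyl}methanol
Product: 12 [5-(benzyloxy)-2-(bromomethyl)phenoxy](tert-butyl)dimethylsilane
Conditions: CBr4, PPh3, CH2Cl2, 0 °C; used at once
Reagents that add atoms: carbon tetrabromide, BrC(Br)(Br)Br
Why: Appel bromination under neutral conditions gives the donor-activated benzyl bromide, which is labile and is therefore taken on without chromatography.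

Step 8
Reactants: 8 (R)-4-benzyl-3-{2-[2-(benzyloxy)-5-bromo-4-methoxyphenyl]acetyl}oxazolidin-2-one; 12 [5-(benzyloxy)-2-(bromomethyl)phenoxy](tert-butyl)dimethylsilane
Product: 14 (R)-4-benzyl-3-[(2R)-2-[2-(benzyloxy)-5-bromo-4-methoxyphenyl]-3-{4-(benzyloxy)-2-[(tert-butyldimethylsilyl)oxy]phenyl}propanoyl]oxazolidin-2-one, via sodium Z-enolate 13 (not isolated)
Conditions: NaHMDS, THF, −78 °C; then 12, −78 to −40 °C
Reagents that add atoms: none
Why: Evans asymmetric alkylation, in which the chelated Z-enolate is attacked by the benzyl bromide on the face opposite the auxiliary's benzyl group, so the (R)-auxiliary should set the future C3 of the lower chroman as R.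

Step 9
Reactants: 14 (R)-4-benzyl-3-[(2R)-2-[2-(benzyloxy)-5-bromo-4-methoxyphenyl]-3-{4-(benzyloxy)-2-[(tert-butyldimethylsilyl)oxy]phenyl}propanoyl]oxazolidin-2-one
Product: 15 (2R)-2-[2-(benzyloxy)-5-bromo-4-methoxyphenyl]-3-{4-(benzyloxy)-2-[(tert-butyldimethylsilyl)oxy]phenyl}propan-1-ol
Conditions: LiBH4, H2O (1 equiv), Et2O/THF, 0 °C
Reagents that add atoms: none
Why: Reductive cleavage of the imide by borohydride gives the primary alcohol without epimerising the α-centre or touching aryl bromide and silyl ether, and returns the auxiliary.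

Step 10
Reactants: 15 (2R)-2-[2-(benzyloxy)-5-bromo-4-methoxyphenyl]-3-{4-(benzyloxy)-2-[(tert-butyldimethylsilyl)oxy]phenyl}propan-1-ol
Product: 16 5-(benzyloxy)-2-[(2R)-2-[2-(benzyloxy)-5-bromo-4-methoxyphenyl]-3-hydroxypropyl]phenol
Conditions: TBAF, THF, 0 °C
Reagents that add atoms: none
Why: Fluoride desilylation of the aryl silyl ether; no other group in 15 responds to TBAF.

Step 11
Reactants: 16 5-(benzyloxy)-2-[(2R)-2-[2-(benzyloxy)-5-bromo-4-methoxyphenyl]-3-hydroxypropyl]phenol
Product: 17 (3R)-7-(benzyloxy)-3-[2-(benzyloxy)-5-bromo-4-methoxyphenyl]chroman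
Conditions: PPh3, DIAD, THF, 0 °C to rt
Reagents that add atoms: none
Why: Intramolecular Mitsunobu etherification (6-exo-tet) joins the phenol to the primary carbon, so the neighbouring stereocentre is not involved.

Step 12
Reactants: 17 (3R)-7-(benzyloxy)-3-[2-(benzyloxy)-5-bromo-4-methoxyphenyl]chroman; 10 4-(benzyloxy)-2-[(tert-butyldimethylsilyl)oxy]benzaldehyde
Product: 20 {4-(benzyloxy)-5-[(3R)-7-(benzyloxy)chroman-3-yl]-2-methoxyphenyl}[4-(benzyloxy)-2-hydroxyphenyl]methanol (both carbinol epimers), via aryllithium 18 (not isolated), via silylated lithium alkoxide 19 (not isolated)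
Conditions: t-BuLi (2 equiv), THF, −78 °C; 10, −78 °C; then TBAF, −78 to 0 °C; pH 7 buffer work-up, Et3N-washed silica
Reagents that add atoms: none
Why: Bromine–lithium exchange and 1,2-addition of the aryllithium to the aldehyde; fluoride then removes the silyl group from whichever oxygen holds it after a possible 1,4-O-to-O shift, and the neutral work-up spares the acid-labile benzhydrol, which is used fresh.

Step 13
Reactants: 21 2-hydroxy-4,5-dimethoxybenzaldehyde
Product: 22 2-(benzyloxy)-4,5-dimethoxybenzaldehyde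
Conditions: BnBr, K2CO3, DMF, 60 °C
Reagents that add atoms: benzyl bromide, BrCc1ccccc1
Why: Williamson ether synthesis on the single phenol.

Step 14
Reactants: 22 2-(benzyloxy)-4,5-dimethoxybenzaldehyde
Product: 24 2-[2-(benzyloxy)-4,5-dimethoxyphenyl]acetaldehyde, via methyl enol ether 23 (not isolated)
Conditions: Ph3P(CH2OMe)Cl, KOtBu, THF, 0 °C to rt; then 2 M HCl, 45 °C; used fresh
Reagents that add atoms: (methoxymethyl)triphenylphosphonium chloride, COC[P+](c1ccccc1)(c1ccccc1)c1ccccc1.[Cl-]; water, O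
Why: The same Wittig methoxymethylenation and enol ether hydrolysis as in step 2 delivers the enolisable arylacetaldehyde.

Step 15
Reactants: 20 {4-(benzyloxy)-5-[(3R)-7-(benzyloxy)chroman-3-yl]-2-methoxyphenyl}[4-(benzyloxy)-2-hydroxyphenyl]methanol; 24 2-[2-(benzyloxy)-4,5-dimethoxyphenyl]acetaldehyde
Product: 27 (3R,4S)-7-(benzyloxy)-3-[2-(benzyloxy)-4,5-dimethoxyphenyl]-4-{4-(benzyloxy)-5-[(3R)-7-(benzyloxy)chroman-3-yl]-2-methoxyphenyl}chroman-2-ol (anomeric mixture), via o-quinone methide 25 (not isolated), via catalyst enamine 26 (not isolated)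
Conditions: (R)-2-[diphenyl(trimethylsilyloxy)methyl]pyrrolidine (20 mol %), PhCO2H (20 mol %), CH2Cl2, 0 °C to rt; 24 (1.5 equiv) added slowly
Reagents that add atoms: none
Why: Benzoic acid ionises the doubly donor-stabilised benzhydrol 20 (either carbinol epimer) to the planar o-quinone methide 25 while the secondary amine converts 24 into the E-enamine 26; the enamine α-carbon adds to the methide carbon (C3–C4), the liberated phenoxide closes onto the iminium carbon (O1–C2, 6-exo-trig), and hydrolysis of the N,O-aminal releases lactol 27 and the amine. The closest known reaction type is the amine-catalysed formal [4+2] annulation of in situ generated o-quinone methides with enolisable aldehydes, an enamine Michael addition followed by hemiacetalisation. C3 is controlled by the catalyst, whose diphenyl(silyloxy)methyl group blocks one enamine face, so that the (R)-amine should give 3R, the mirror image of the sense known for the (S)-amine in enamine Michael additions to nitroalkenes. C4 is fixed in the same bond-forming event by the synclinal approach of the two trigonal carbons, which corresponds to the 3,4-trans ring and hence to 4S. The step needs catalyst control to prevail over the resident (R)-chroman centre and trans to prevail over cis; the first is secured by the distance of that centre from the reacting carbon (a wrong isomer would be a separable diastereomer), the second by the fact that C3 stays epimerisable through the open hydroxy aldehyde, so the trans lactol is also the thermodynamic product. Chemoselectivity should rest on the conjugated, strongly nucleophilic arylacetaldehyde enamine outrunning arene attack on the methide, with the aldehyde in excess to offset self-aldolisation.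

Step 16
Reactants: 27 (3R,4S)-7-(benzyloxy)-3-[2-(benzyloxy)-4,5-dimethoxyphenyl]-4-{4-(benzyloxy)-5-[(3R)-7-(benzyloxy)chroman-3-yl]-2-methoxyphenyl}chroman-2-ol
Product: 28 (3R,4S)-7-(benzyloxy)-3-[2-(benzyloxy)-4,5-dimethoxyphenyl]-4-{4-(benzyloxy)-5-[(3R)-7-(benzyloxy)chroman-3-yl]-2-methoxyphenyl}chroman
Conditions: Et3SiH, BF3·OEt2, CH2Cl2, −78 to −30 °C
Reagents that add atoms: none
Why: Ionic hydrogenation of the lactol: BF3 opens it to the cyclic oxocarbenium ion, which triethylsilane reduces at C2, and at low temperature the benzyl ethers and the C3 and C4 centres should stay untouched.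

Step 17
Reactants: 28 (3R,4S)-7-(benzyloxy)-3-[2-(benzyloxy)-4,5-dimethoxyphenyl]-4-{4-(benzyloxy)-5-[(3R)-7-(benzyloxy)chroman-3-yl]-2-methoxyphenyl}chroman
Product: 29 (3R,4S)-3-(2-hydroxy-4,5-dimethoxyphenyl)-4-{4-hydroxy-5-[(3R)-7-hydroxychroman-3-yl]-2-methoxyphenyl}chroman-7-ol
Conditions: H2 (1 atm), 10% Pd/C, THF/MeOH, rt
Reagents that add atoms: none
Why: Catalytic hydrogenolysis cleaves the four O-benzyl bonds; the chroman C–O bonds are not benzylic and the diarylmethine C–C bonds are inert to Pd/H2, so the three stereocentres remain.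

Compound list
1 | 5-bromo-2-hydroxy-4-methoxybenzaldehyde | COc1cc(O)c(C=O)cc1Br | starting material
2 | 2-(benzyloxy)-5-bromo-4-methoxybenzaldehyde | COc1cc(OCc2ccccc2)c(C=O)cc1Br | intermediate
3 | 1-(benzyloxy)-4-bromo-5-methoxy-2-(2-methoxyethenyl)benzene (E/Z mixture) | COC=Cc1cc(Br)c(OC)cc1OCc1ccccc1 | intermediate
4 | 2-[2-(benzyloxy)-5-bromo-4-methoxyphenyl]acetaldehyde | COc1cc(OCc2ccccc2)c(CC=O)cc1Br | intermediate
5 | 2-[2-(benzyloxy)-5-bromo-4-methoxyphenyl]acetic acid | COc1cc(OCc2ccccc2)c(CC(=O)O)cc1Br | intermediate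
6 | (R)-4-benzyloxazolidin-2-one | O=C1N[C@H](Cc2ccccc2)CO1 | starting material
7 | 2-[2-(benzyloxy)-5-bromo-4-methoxyphenyl]acetic pivalic anhydride | CC(C)(C)C(=O)OC(=O)Cc1cc(Br)c(OC)cc1OCc1ccccc1 | intermediate
8 | (R)-4-benzyl-3-{2-[2-(benzyloxy)-5-bromo-4-methoxyphenyl]acetyl}oxazolidin-2-one | COc1cc(OCc2ccccc2)c(CC(=O)N2C(=O)OC[C@H]2Cc2ccccc2)cc1Br | intermediate
9 | 4-(benzyloxy)-2-hydroxybenzaldehyde | O=Cc1ccc(OCc2ccccc2)cc1O | starting material
10 | 4-(benzyloxy)-2-[(tert-butyldimethylsilyl)oxy]benzaldehyde | CC(C)(C)[Si](C)(C)Oc1cc(OCc2ccccc2)ccc1C=O | intermediate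
11 | {4-(benzyloxy)-2-[(tert-butyldimethylsilyl)oxy]phenyl}methanol | CC(C)(C)[Si](C)(C)Oc1cc(OCc2ccccc2)ccc1CO | intermediate
12 | [5-(benzyloxy)-2-(bromomethyl)phenoxy](tert-butyl)dimethylsilane | CC(C)(C)[Si](C)(C)Oc1cc(OCc2ccccc2)ccc1CBr | intermediate
13 | sodium (Z)-enolate of 8 | [Na+].[O-]/C(=C\c1cc(Br)c(OC)cc1OCc1ccccc1)N1C(=O)OC[C@H]1Cc1ccccc1 | intermediate
14 | (R)-4-benzyl-3-[(2R)-2-[2-(benzyloxy)-5-bromo-4-methoxyphenyl]-3-{4-(benzyloxy)-2-[(tert-butyldimethylsilyl)oxy]phenyl}propanoyl]oxazolidin-2-one | COc1cc(OCc2ccccc2)c([C@@H](Cc2ccc(OCc3ccccc3)cc2O[Si](C)(C)C(C)(C)C)C(=O)N2C(=O)OC[C@H]2Cc2ccccc2)cc1Br | intermediate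
15 | (2R)-2-[2-(benzyloxy)-5-bromo-4-methoxyphenyl]-3-{4-(benzyloxy)-2-[(tert-butyldimethylsilyl)oxy]phenyl}propan-1-ol | COc1cc(OCc2ccccc2)c([C@@H](Cc2ccc(OCc3ccccc3)cc2O[Si](C)(C)C(C)(C)C)CO)cc1Br | intermediate
16 | 5-(benzyloxy)-2-[(2R)-2-[2-(benzyloxy)-5-bromo-4-methoxyphenyl]-3-hydroxypropyl]phenol | COc1cc(OCc2ccccc2)c([C@@H](Cc2ccc(OCc3ccccc3)cc2O)CO)cc1Br | intermediate
17 | (3R)-7-(benzyloxy)-3-[2-(benzyloxy)-5-bromo-4-methoxyphenyl]chroman | COc1cc(OCc2ccccc2)c([C@@H]2COc3cc(OCc4ccccc4)ccc3C2)cc1Br | intermediate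
18 | {4-(benzyloxy)-5-[(3R)-7-(benzyloxy)chroman-3-yl]-2-methoxyphenyl}lithium | COc1cc(OCc2ccccc2)c([C@@H]2COc3cc(OCc4ccccc4)ccc3C2)cc1[Li] | intermediate
19 | lithium alkoxide of the O-silylated benzhydrol (both carbinol epimers; the silyl group may shift to the carbinol oxygen) | [Li+].[O-]C(c1ccc(OCc2ccccc2)cc1O[Si](C)(C)C(C)(C)C)c1cc([C@@H]2COc3cc(OCc4ccccc4)ccc3C2)c(OCc2ccccc2)cc1OC | intermediate
20 | {4-(benzyloxy)-5-[(3R)-7-(benzyloxy)chroman-3-yl]-2-methoxyphenyl}[4-(benzyloxy)-2-hydroxyphenyl]methanol (both carbinol epimers) | OC(c1ccc(OCc2ccccc2)cc1O)c1cc([C@@H]2COc3cc(OCc4ccccc4)ccc3C2)c(OCc2ccccc2)cc1OC | intermediate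
21 | 2-hydroxy-4,5-dimethoxybenzaldehyde | COc1cc(O)c(C=O)cc1OC | starting material
22 | 2-(benzyloxy)-4,5-dimethoxybenzaldehyde | COc1cc(OCc2ccccc2)c(C=O)cc1OC | intermediate
23 | 1-(benzyloxy)-4,5-dimethoxy-2-(2-methoxyethenyl)benzene (E/Z mixture) | COC=Cc1cc(OC)c(OC)cc1OCc1ccccc1 | intermediate
24 | 2-[2-(benzyloxy)-4,5-dimethoxyphenyl]acetaldehyde | COc1cc(OCc2ccccc2)c(CC=O)cc1OC | intermediate
25 | 3-(benzyloxy)-6-{[4-(benzyloxy)-5-[(3R)-7-(benzyloxy)chroman-3-yl]-2-methoxyphenyl]methylidene}cyclohexa-2,4-dien-1-one (o-quinone methide, alkene geometry not fixed) | O=C1C=C(OCc2ccccc2)C=CC1=Cc1cc([C@@H]2COc3cc(OCc4ccccc4)ccc3C2)c(OCc2ccccc2)cc1OC | intermediate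
26 | (2R)-1-{(E)-2-[2-(benzyloxy)-4,5-dimethoxyphenyl]ethenyl}-2-{diphenyl[(trimethylsilyl)oxy]methyl}pyrrolidine | COc1cc(OCc2ccccc2)c(/C=C/N2CCC[C@@H]2C(c2ccccc2)(c2ccccc2)O[Si](C)(C)C)cc1OC | intermediate
27 | (3R,4S)-7-(benzyloxy)-3-[2-(benzyloxy)-4,5-dimethoxyphenyl]-4-{4-(benzyloxy)-5-[(3R)-7-(benzyloxy)chroman-3-yl]-2-methoxyphenyl}chroman-2-ol (trans, anomeric mixture) | COc1cc(OCc2ccccc2)c([C@@H]2C(O)Oc3cc(OCc4ccccc4)ccc3[C@H]2c2cc([C@@H]3COc4cc(OCc5ccccc5)ccc4C3)c(OCc3ccccc3)cc2OC)cc1OC | intermediate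
28 | (3R,4S)-7-(benzyloxy)-3-[2-(benzyloxy)-4,5-dimethoxyphenyl]-4-{4-(benzyloxy)-5-[(3R)-7-(benzyloxy)chroman-3-yl]-2-methoxyphenyl}chroman | COc1cc(OCc2ccccc2)c([C@@H]2COc3cc(OCc4ccccc4)ccc3[C@H]2c2cc([C@@H]3COc4cc(OCc5ccccc5)ccc4C3)c(OCc3ccccc3)cc2OC)cc1OC | intermediate
29 | (3R,4S)-3-(2-hydroxy-4,5-dimethoxyphenyl)-4-{4-hydroxy-5-[(3R)-7-hydroxychroman-3-yl]-2-methoxyphenyl}chroman-7-ol | COc1cc(O)c([C@@H]2COc3cc(O)ccc3[C@H]2c2cc([C@@H]3COc4cc(O)ccc4C3)c(O)cc2OC)cc1OC | target

Total step count: 17.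
Longest linear sequence: 12 steps (1 to 29 through steps 1–4, 8–12 and 15–17).

Steps most likely to fail

Step 15. The face at which the methide carbon is attacked may be poorly controlled, and material may be lost through self-condensation of the aldehyde or arene attack on the methide. The fallback keeps the disconnection but moves the chirality to a Brønsted acid that binds the electrophile. It sets out from 24 and 20 and returns at 27. Aldehyde 24 is condensed with benzyl carbamate (PPTS cat., toluene, reflux with removal of water) to benzyl N-{(E)-2-[2-(benzyloxy)-4,5-dimethoxyphenyl]ethenyl}carbamate F1. A BINOL-derived chiral phosphoric acid (the antipode that delivers 4S) then ionises 20 and holds methide 25 and F1 in a hydrogen-bonded ion pair. The resulting [4+2] cycloaddition should give benzyl N-[(3R,4S)-7-(benzyloxy)-3-[2-(benzyloxy)-4,5-dimethoxyphenyl]-4-{4-(benzyloxy)-5-[(3R)-7-(benzyloxy)chroman-3-yl]-2-methoxyphenyl}chroman-2-yl]carbamate F2. Aqueous acid (TFA, THF/H2O) hydrolyses this N,O-aminal to lactol 27, in which C3 can settle trans to the C4 centre fixed in the cycloaddition.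

Step 12. The silyl group may transfer to the new alkoxide and silanolate may then be lost, which would set the quinone methide free in a basic medium and divert it to oligomers; the benzhydrol may also ionise during isolation. The fallback passes through a stable ketone, sets out from 17 and returns at 20. 4-(Benzyloxy)-2-hydroxybenzoic acid (commercial) is converted with acetone, SOCl2 and DMAP in DME into 7-(benzyloxy)-2,2-dimethyl-4H-1,3-benzodioxin-4-one F3. Aryllithium 18, made from 17 as in step 12, adds to F3, and collapse of the adduct should leave, as its unreactive phenoxide, {4-(benzyloxy)-5-[(3R)-7-(benzyloxy)chroman-3-yl]-2-methoxyphenyl}[4-(benzyloxy)-2-hydroxyphenyl]methanone F4. This ketone can be purified and stored, and NaBH4 (THF/MeOH, 0 °C) reduces it under basic conditions to 20 directly before step 15.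

Step 16. The oxocarbenium ion may lose the C3 proton (enol ether formation and re-protonation, which would scramble C3), or the electron-rich diarylmethine may fragment at C3–C4 under the Lewis acid. The fallback avoids cations, sets out from 27 and returns at 28. NaBH4 (THF/MeOH, 0 °C) reduces the open hydroxy aldehyde form of 27 to (2R,3S)-2-[2-(benzyloxy)-4,5-dimethoxyphenyl]-3-[4-(benzyloxy)-2-hydroxyphenyl]-3-{4-(benzyloxy)-5-[(3R)-7-(benzyloxy)chroman-3-yl]-2-methoxyphenyl}propan-1-ol F5. Mitsunobu etherification (PPh3, DIAD, THF) then closes the pyran ring at the primary carbon to give 28 without touching C3 or C4.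

Further compounds
F1 | step 15 | benzyl N-{(E)-2-[2-(benzyloxy)-4,5-dimethoxyphenyl]ethenyl}carbamate | COc1cc(OCc2ccccc2)c(/C=C/NC(=O)OCc2ccccc2)cc1OC
F2 | step 15 | benzyl N-[(3R,4S)-7-(benzyloxy)-3-[2-(benzyloxy)-4,5-dimethoxyphenyl]-4-{4-(benzyloxy)-5-[(3R)-7-(benzyloxy)chroman-3-yl]-2-methoxyphenyl}chroman-2-yl]carbamate (C2 not assigned) | COc1cc(OCc2ccccc2)c([C@@H]2C(NC(=O)OCc3ccccc3)Oc3cc(OCc4ccccc4)ccc3[C@H]2c2cc([C@@H]3COc4cc(OCc5ccccc5)ccc4C3)c(OCc3ccccc3)cc2OC)cc1OC
F3 | step 12 | 7-(benzyloxy)-2,2-dimethyl-4H-1,3-benzodioxin-4-one | CC1(C)OC(=O)c2ccc(OCc3ccccc3)cc2O1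
F4 | step 12 | {4-(benzyloxy)-5-[(3R)-7-(benzyloxy)chroman-3-yl]-2-methoxyphenyl}[4-(benzyloxy)-2-hydroxyphenyl]methanone | O=C(c1ccc(OCc2ccccc2)cc1O)c1cc([C@@H]2COc3cc(OCc4ccccc4)ccc3C2)c(OCc2ccccc2)cc1OC
F5 | step 16 | (2R,3S)-2-[2-(benzyloxy)-4,5-dimethoxyphenyl]-3-[4-(benzyloxy)-2-hydroxyphenyl]-3-{4-(benzyloxy)-5-[(3R)-7-(benzyloxy)chroman-3-yl]-2-methoxyphenyl}propan-1-ol | COc1cc(OCc2ccccc2)c([C@H](CO)[C@@H](c2ccc(OCc3ccccc3)cc2O)c2cc([C@@H]3COc4cc(OCc5ccccc5)ccc4C3)c(OCc3ccccc3)cc2OC)cc1OC
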